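The seven-membered ring B is disconnected at its only olefin, C8=C9, the trisubstituted enal double bond whose C8 carries the formyl carbon C14. Ring-closing metathesis between an allyl group on the quaternary carbon C1 and a 2-substituted acrylate tethered through C5–C7 closes ring B on a monocyclic β-methoxy cyclopentanone that holds only the C1 stereocentre, set by asymmetric conjugate addition. In one operation the flexible cyclopentanone becomes a rigid hydroazulene; after loss of methanol its angular methyl directs isopropyl addition at C4 and hydroboration of C5=C6, which installs H-5 and O-6 together. The ring ester is finally adjusted to the aldehyde and C6 is acylated.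

Key step: step 6

Remark on numbering and assumptions: daucane numbering is used (ring A: C1 quaternary with methyl C15, C2, C3, C4 carbinol with isopropyl, C5 ring-fusion CH; ring B: C1, C5, C6 acyloxy carbon, C7, C8 bearing C14, C9, C10). In step 2 the ligand antipode that gives the R-configured C1 is assumed, and 11 and 12 are carried as mixtures at C5 and C6, which step 7 erases.

Step 1
Reactants: 1 3-ethoxycyclopent-2-en-1-one; 2 allylmagnesium bromide
Product: 4 3-(prop-2-en-1-yl)cyclopent-2-en-1-one, via bromomagnesium alkoxide adduct 3 (not isolated)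
Conditions: THF, 0 °C; then 1 M aq. HCl, 0 °C, short contact
Reagents that add atoms: water, O
Why: 1,2-addition of the Grignard reagent to the vinylogous ester followed by acid-induced loss of ethanol with carbonyl transposition (Stork–Danheiser sequence) should give the 3-allyl enone, cold and brief acid contact keeping the allyl olefin out of conjugation.

Step 2
Reactants: 4 3-(prop-2-en-1-yl)cyclopent-2-en-1-one
Product: 6 trimethyl{[(3R)-3-methyl-3-(prop-2-en-1-yl)cyclopent-1-en-1-yl]oxy}silane, via dimethylaluminium enolate 5 (not isolated)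
Conditions: Me3Al, copper thiophene-2-carboxylate (5 mol %), chiral BINOL-derived phosphoramidite ligand (10 mol %), Et2O, −30 °C; then TMSOTf, −30 to 0 °C
Reagents that add atoms: trimethylaluminium, C[Al](C)C; trimethylsilyl trifluoromethanesulfonate, C[Si](C)(C)OS(=O)(=O)C(F)(F)F
Why: copper-catalysed asymmetric conjugate addition of trimethylaluminium to β-substituted cyclic enones is an established route to all-carbon quaternary centres, the ligand antipode being chosen so that methyl adds to the face of C1 giving the R centre, and silylation of the aluminium enolate preserves the C4–C5 enolate regiochemistry that direct enolisation of the ketone would not give.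

Step 3
Reactants: 7 trimethyl phosphonoacetate; 8 2-bromo-1,1-dimethoxyethane
Product: 9 methyl 2-(dimethoxyphosphoryl)-4,4-dimethoxybutanoate (racemic)
Conditions: NaH, DMF, 0 °C; then NaI (cat.), 80 °C
Reagents that add atoms: none
Why: SN2 C-alkylation of the sodium salt of the phosphonoacetate with the primary bromide, slow for a β-dialkoxy bromide but driven by heat and iodide catalysis.

Step 4
Reactants: 9 methyl 2-(dimethoxyphosphoryl)-4,4-dimethoxybutanoate
Product: 10 methyl 4,4-dimethoxy-2-methylidenebutanoate
Conditions: 37% aq. CH2O, K2CO3, H2O, rt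
Reagents that add atoms: formaldehyde, C=O
Why: Horner–Wadsworth–Emmons olefination with aqueous formaldehyde converts α-substituted phosphonoacetates into 2-substituted acrylates under carbonate conditions that leave the acetal intact.

Step 5
Reactants: 6 trimethyl{[(3R)-3-methyl-3-(prop-2-en-1-yl)cyclopent-1-en-1-yl]oxy}silane; 10 methyl 4,4-dimethoxy-2-methylidenebutanoate
Product: 11 methyl 4-methoxy-4-[(2R)-2-methyl-5-oxo-2-(prop-2-en-1-yl)cyclopentyl]-2-methylidenebutanoate (mixture at C5 and C6)
Conditions: TMSOTf (10 mol %), CH2Cl2, −78 °C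
Reagents that add atoms: none
Why: Mukaiyama aldol-type addition of the silyl enol ether to the oxocarbenium ion formed from the acetal forms the C5–C6 bond at the regiodefined enol carbon, and no stereocontrol is needed because C5 and C6 are flattened in step 7 and reset in step 9.

Step 6
Reactants: 11 methyl 4-methoxy-4-[(2R)-2-methyl-5-oxo-2-(prop-2-en-1-yl)cyclopentyl]-2-methylidenebutanoate
Product: 12 methyl (8aR)-4-methoxy-8a-methyl-3-oxo-1,2,3,3a,4,5,8,8a-octahydroazulene-6-carboxylate (mixture at C5 and C6)
Conditions: second-generation Grubbs catalyst (5 mol %), 1,4-benzoquinone (10 mol %), toluene (2 mM), 80 °C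
Reagents that add atoms: none
Why: The ruthenium alkylidene loads onto the monosubstituted allyl olefin, undergoes [2+2] cycloaddition with the tethered 1,1-disubstituted acrylate and cycloreversion with loss of ethene, forming the trisubstituted C8=C9 enoate. The closest known reaction type is ring-closing metathesis of 2-substituted acrylates with terminal olefins to five- to seven-membered cyclic enoates. Ring B is closed as a seven-membered carbocycle by olefin metathesis on both the cis- and the trans-disposed C1/C5 diastereomers, each giving a fused hydroazulene; no stereocentre is created and the new olefin is necessarily cis within the ring. The step needs ring closure to win over cross-metathesis dimerisation at the allyl terminus and over allyl-to-propenyl migration, which the geminal substitution at C1, the poor homodimerisation of the acrylate, high dilution and the benzoquinone additive should secure. Closing the ring before methanol is eliminated also fixes the later C5=C6 geometry, which an elimination on the monocycle would not control.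

Step 7
Reactants: 12 methyl (8aR)-4-methoxy-8a-methyl-3-oxo-1,2,3,3a,4,5,8,8a-octahydroazulene-6-carboxylate
Product: 13 methyl (8aR)-8a-methyl-3-oxo-1,2,3,5,8,8a-hexahydroazulene-6-carboxylate
Conditions: TsOH·H2O (10 mol %), toluene, 50 °C
Reagents that add atoms: none
Why: acid-catalysed β-elimination of methanol through the C4 enol converges all diastereomers of 12 to one enone whose C5=C6 geometry is imposed by the ring, the mild temperature being meant to keep the skipped C5=C6/C8=C9 diene from moving into conjugation.

Step 8
Reactants: 13 methyl (8aR)-8a-methyl-3-oxo-1,2,3,5,8,8a-hexahydroazulene-6-carboxylate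
Product: 14 methyl (3R,8aR)-3-hydroxy-8a-methyl-3-(propan-2-yl)-1,2,3,5,8,8a-hexahydroazulene-6-carboxylate
Conditions: i-PrMgCl, CeCl3, THF, −78 to −40 °C; aq. NH4Cl
Reagents that add atoms: isopropylmagnesium chloride, CC(C)[Mg]Cl
Why: organocerium 1,2-addition to the enone (low basicity, no conjugate addition, ester untouched at low temperature) is expected from the α-face, anti to the β-oriented angular methyl that sits 1,3 to C4, which places the new hydroxyl β and the isopropyl group α.

Step 9
Reactants: 14 methyl (3R,8aR)-3-hydroxy-8a-methyl-3-(propan-2-yl)-1,2,3,5,8,8a-hexahydroazulene-6-carboxylate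
Product: 16 methyl (3R,3aS,4S,8aR)-3,4-dihydroxy-8a-methyl-3-(propan-2-yl)-1,2,3,3a,4,5,8,8a-octahydroazulene-6-carboxylate, via bis-boranyl intermediate 15 (not isolated)
Conditions: BH3·SMe2, THF, 0 °C to rt; then 30% H2O2, aq. NaOAc, 0 °C to rt
Reagents that add atoms: hydrogen peroxide, OO
Why: hydroboration–oxidation places boron on the less substituted C6 and hydrogen on C5 in a syn addition that is expected on the α-face, anti to the angular methyl and to the pseudo-axial allylic C4–oxygen (the isopropyl group lying pseudo-equatorial), so that H-5 and the C6 hydroxyl both become α (trans ring fusion), while the electron-poor C8=C9 enoate is left alone and buffered oxidation retains configuration at C6.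

Step 10
Reactants: 16 methyl (3R,3aS,4S,8aR)-3,4-dihydroxy-8a-methyl-3-(propan-2-yl)-1,2,3,3a,4,5,8,8a-octahydroazulene-6-carboxylate
Product: 17 (3R,3aS,4S,8aR)-6-(hydroxymethyl)-8a-methyl-3-(propan-2-yl)-1,2,3,3a,4,5,8,8a-octahydroazulene-3,4-diol
Conditions: i-Bu2AlH (DIBAL-H), CH2Cl2, −78 to 0 °C; aq. potassium sodium tartrate
Reagents that add atoms: none
Why: diisobutylaluminium hydride reduces the α,β-unsaturated ester in a 1,2-fashion to the primary allylic alcohol without touching the olefin or any stereocentre.

Step 11
Reactants: 17 (3R,3aS,4S,8aR)-6-(hydroxymethyl)-8a-methyl-3-(propan-2-yl)-1,2,3,3a,4,5,8,8a-octahydroazulene-3,4-diol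
Product: 18 (3R,3aS,4S,8aR)-3,4-dihydroxy-8a-methyl-3-(propan-2-yl)-1,2,3,3a,4,5,8,8a-octahydroazulene-6-carbaldehyde
Conditions: MnO2 (activated, excess), CH2Cl2, rt
Reagents that add atoms: none
Why: activated MnO2 oxidises allylic alcohols selectively, so only the primary allylic C14 hydroxyl should become the aldehyde while the secondary C6 and tertiary C4 hydroxyls remain.

Step 12
Reactants: 18 (3R,3aS,4S,8aR)-3,4-dihydroxy-8a-methyl-3-(propan-2-yl)-1,2,3,3a,4,5,8,8a-octahydroazulene-6-carbaldehyde; 19 4-acetoxybenzoic acid
Product: 20 (3R,3aS,4S,8aR)-6-formyl-3-hydroxy-8a-methyl-3-(propan-2-yl)-1,2,3,3a,4,5,8,8a-octahydroazulen-4-yl 4-(acetyloxy)benzoate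
Conditions: DCC, DMAP (cat.), CH2Cl2, 0 °C to rt
Reagents that add atoms: none
Why: Steglich esterification acylates the secondary C6 hydroxyl with retention, the tertiary C4 hydroxyl being too hindered to react and the acetate keeping the phenol from competing.

Step 13
Reactants: 20 (3R,3aS,4S,8aR)-6-formyl-3-hydroxy-8a-methyl-3-(propan-2-yl)-1,2,3,3a,4,5,8,8a-octahydroazulen-4-yl 4-(acetyloxy)benzoate
Product: 21 (3R,3aS,4S,8aR)-6-formyl-3-hydroxy-8a-methyl-3-(propan-2-yl)-1,2,3,3a,4,5,8,8a-octahydroazulen-4-yl 4-hydroxybenzoate
Conditions: K2CO3 (0.3 equiv), MeOH, 0 °C, short contact; aq. NH4Cl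
Reagents that add atoms: none
Why: carbonate-catalysed methanolysis cleaves a phenyl acetate far faster than the hindered secondary alkyl benzoate, whose carbonyl is further deactivated once the para-phenoxide forms, so brief treatment at 0 °C should release the phenol without touching the enal.

Compound list
1 | 3-ethoxycyclopent-2-en-1-one | CCOC1=CC(=O)CC1 | starting material
2 | allylmagnesium bromide | C=CC[Mg]Br | starting material
3 | bromomagnesium alkoxide of 3-ethoxy-1-(prop-2-en-1-yl)cyclopent-2-en-1-ol (racemic, not isolated) | CCOC1=CC(CC=C)(O[Mg]Br)CC1 | intermediate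
4 | 3-(prop-2-en-1-yl)cyclopent-2-en-1-one | C=CCC1=CC(=O)CC1 | intermediate
5 | dimethylaluminium enolate of (R)-3-methyl-3-(prop-2-en-1-yl)cyclopentanone (not isolated) | C[Al](C)OC1=C[C@@](C)(CC=C)CC1 | intermediate
6 | trimethyl{[(3R)-3-methyl-3-(prop-2-en-1-yl)cyclopent-1-en-1-yl]oxy}silane | C[Si](C)(C)OC1=C[C@@](C)(CC=C)CC1 | intermediate
7 | trimethyl phosphonoacetate | COC(=O)CP(=O)(OC)OC | starting material
8 | 2-bromo-1,1-dimethoxyethane | COC(CBr)OC | starting material
9 | methyl 2-(dimethoxyphosphoryl)-4,4-dimethoxybutanoate (racemic) | COC(=O)C(CC(OC)OC)P(=O)(OC)OC | intermediate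
10 | methyl 4,4-dimethoxy-2-methylidenebutanoate | COC(=O)C(=C)CC(OC)OC | intermediate
11 | methyl 4-methoxy-4-[(2R)-2-methyl-5-oxo-2-(prop-2-en-1-yl)cyclopentyl]-2-methylidenebutanoate (mixture at C5 and C6, left undefined) | COC(=O)C(=C)CC(OC)C1C(=O)CC[C@]1(C)CC=C | intermediate
12 | methyl (8aR)-4-methoxy-8a-methyl-3-oxo-1,2,3,3a,4,5,8,8a-octahydroazulene-6-carboxylate (mixture at C5 and C6, left undefined) | O=C1CC[C@]2(C)CC=C(C(=O)OC)CC(OC)C12 | intermediate
13 | methyl (8aR)-8a-methyl-3-oxo-1,2,3,5,8,8a-hexahydroazulene-6-carboxylate | O=C1CC[C@]2(C)CC=C(C(=O)OC)CC=C12 | intermediate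
14 | methyl (3R,8aR)-3-hydroxy-8a-methyl-3-(propan-2-yl)-1,2,3,5,8,8a-hexahydroazulene-6-carboxylate | CC(C)[C@]1(O)CC[C@]2(C)CC=C(C(=O)OC)CC=C12 | intermediate
15 | bis-boranyl intermediate: C4–O–BH2 and C6–BH2 (α), H-5 α (not isolated) | CC(C)[C@]1(OB)CC[C@]2(C)CC=C(C(=O)OC)C[C@H](B)[C@H]21 | intermediate
16 | methyl (3R,3aS,4S,8aR)-3,4-dihydroxy-8a-methyl-3-(propan-2-yl)-1,2,3,3a,4,5,8,8a-octahydroazulene-6-carboxylate | CC(C)[C@]1(O)CC[C@]2(C)CC=C(C(=O)OC)C[C@H](O)[C@H]21 | intermediate
17 | (3R,3aS,4S,8aR)-6-(hydroxymethyl)-8a-methyl-3-(propan-2-yl)-1,2,3,3a,4,5,8,8a-octahydroazulene-3,4-diol | CC(C)[C@]1(O)CC[C@]2(C)CC=C(CO)C[C@H](O)[C@H]21 | intermediate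
18 | (3R,3aS,4S,8aR)-3,4-dihydroxy-8a-methyl-3-(propan-2-yl)-1,2,3,3a,4,5,8,8a-octahydroazulene-6-carbaldehyde | CC(C)[C@]1(O)CC[C@]2(C)CC=C(C=O)C[C@H](O)[C@H]21 | intermediate
19 | 4-acetoxybenzoic acid | CC(=O)Oc1ccc(cc1)C(O)=O | starting material
20 | (3R,3aS,4S,8aR)-6-formyl-3-hydroxy-8a-methyl-3-(propan-2-yl)-1,2,3,3a,4,5,8,8a-octahydroazulen-4-yl 4-(acetyloxy)benzoate | CC(C)[C@]1(O)CC[C@]2(C)CC=C(C=O)C[C@H](OC(=O)c3ccc(OC(C)=O)cc3)[C@H]21 | intermediate
21 | (3R,3aS,4S,8aR)-6-formyl-3-hydroxy-8a-methyl-3-(propan-2-yl)-1,2,3,3a,4,5,8,8a-octahydroazulen-4-yl 4-hydroxybenzoate | CC(C)[C@]1(O)CC[C@]2(C)CC=C(C=O)C[C@H](OC(=O)c3ccc(O)cc3)[C@H]21 | target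

Total step count: 13. Longest linear sequence: 11 steps (steps 1, 2 and 5 to 13; steps 3 and 4 make the side fragment 10).

Steps most likely to fail

Step 9 (hydroboration). Borane may be delivered to the β-face, syn to the angular methyl, if the α-isopropyl group at C4 screens the α-face more than expected; this would give the cis-fused C5/C6 epimers. Partial attack on the enoate is a second risk. The fallback inverts the order of events at C4 and C5/C6 and sets out from 13. Ketalisation with 1,2-bis(trimethylsilyloxy)ethane and catalytic TMSOTf at −78 °C should give the ethylene ketal F1, in which both faces at C4 carry oxygen, so that only the angular methyl differentiates the faces of C5=C6. Hydroboration–oxidation as in step 9 should then give the 6α-hydroxy ketal F2, and pyridinium p-toluenesulfonate in wet acetone should release the trans-fused β-hydroxy ketone F3. Addition of i-PrMgCl/CeCl3 to F3 is expected anti to the adjacent C5–C6 bond, from the α-face, and rejoins the route at 16.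

Step 8 (isopropyl addition). β-Hydride transfer from the secondary alkyl nucleophile (reduction of the ketone) and enolisation may outrun addition, and facial selectivity may be incomplete. The fallback sets out from 13 and uses an sp2 nucleophile that cannot reduce: isopropenylmagnesium bromide with CeCl3 should give the isopropenyl carbinol F4. Hydrogenation with RhCl(PPh3)3 and H2, selective for the 1,1-disubstituted olefin over the two trisubstituted ring olefins, then returns to 14. If facial selectivity rather than reduction is the problem, the detour through F1 to F3 above bypasses this step as well.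

Step 6 (ring-closing metathesis). Cross-metathesis oligomerisation at the allyl terminus, or allyl-to-propenyl isomerisation followed by ring contraction, may compete with closure onto the electron-poor acrylate. The fallback closes the same C8=C9 bond by an intramolecular Horner–Wadsworth–Emmons reaction and sets out from 6 and 9. TMSOTf-catalysed addition of 6 to the acetal of 9 should give the phosphonate F5; ozonolysis of its allyl group (O3, CH2Cl2/MeOH, −78 °C; Me2S) should give the aldehyde F6; and LiCl with i-Pr2NEt in MeCN at high dilution should close the ring and come back to the route at 12.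

Further compounds
F1 | step 9 | ethylene ketal (1,3-dioxolane at C4) of 13 | O1CCOC12CC[C@]3(C)CC=C(C(=O)OC)CC=C23
F2 | step 9 | 6α-hydroxy ketal with H-5 α (trans-fused) | O1CCOC12CC[C@]3(C)CC=C(C(=O)OC)C[C@H](O)[C@@H]23
F3 | step 9 | methyl (3aS,4S,8aR)-4-hydroxy-8a-methyl-3-oxo-1,2,3,3a,4,5,8,8a-octahydroazulene-6-carboxylate | O=C1CC[C@]2(C)CC=C(C(=O)OC)C[C@H](O)[C@@H]12
F4 | step 8 | methyl (3R,8aR)-3-hydroxy-8a-methyl-3-(prop-1-en-2-yl)-1,2,3,5,8,8a-hexahydroazulene-6-carboxylate | CC(=C)[C@]1(O)CC[C@]2(C)CC=C(C(=O)OC)CC=C12
F5 | step 6 | methyl 2-(dimethoxyphosphoryl)-4-methoxy-4-[(2R)-2-methyl-5-oxo-2-(prop-2-en-1-yl)cyclopentyl]butanoate (mixture of diastereomers) | COC(=O)C(CC(OC)C1C(=O)CC[C@]1(C)CC=C)P(=O)(OC)OC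
F6 | step 6 | methyl 2-(dimethoxyphosphoryl)-4-methoxy-4-[(2R)-2-methyl-5-oxo-2-(2-oxoethyl)cyclopentyl]butanoate (mixture of diastereomers) | COC(=O)C(CC(OC)C1C(=O)CC[C@]1(C)CC=O)P(=O)(OC)OC
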